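**Plan**

- Retrosynthesis: the three phenol O–CH2OMe bonds are cut first. Ring C is then opened at O1–C2 together with the C3–H bond, which gives an open-chain 2-aryl enone with one free ortho phenol. The enone is cut at C3–C4 into an A-ring salicylaldehyde and a B-ring 1-arylvinyl anion. The C4–C4a bond and the two aryl–prenyl bonds lead back to phloroglucinol, 4-hydroxyacetophenone and prenyl bromide.
- Forward: the A ring (steps 1–6) and the B ring (steps 7–9) are prenylated separately, joined at C3–C4 (step 10) and oxidised to the enone (step 11). Ring C, the only ring made, closes in step 13.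
- Enabling feature: in ring C, C2 is an unsubstituted CH2 between O1 and C3, and C3 is the only stereocentre and lies alpha to the C4 ketone. Ring C is therefore the conjugate adduct of the O1 phenol with the terminal methylene of a 2-aryl enone, and its configuration is decided only by the face on which C3 is protonated.
- Stereochemistry: (3R) comes from catalyst-controlled protonation of the enol formed in the ring closure. No base is used afterwards, so that C3 is not scrambled.

Key step: step 13

Assumption: which pseudo-enantiomeric cinchona squaramide (quinine or quinidine series) leads to 3R cannot be predicted safely for this new closure; both are available, and the one that gives the drawn configuration is used in step 13.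

**Step 1**
Reactants: 1 benzene-1,3,5-triol (phloroglucinol)
Product: 2 3,5-bis(methoxymethoxy)phenol
Conditions: MOMCl (2.0 equiv), i-Pr2NEt, DMF, 0 °C → rt; chromatography
Reagents that add atoms: chloromethyl methyl ether (MOMCl), COCCl
Why: Williamson-type O-alkylation of the phenoxide with about two equivalents of the chloromethyl ether should give the bis-acetal as the main component of a statistical mixture, from which it is separated by chromatography.

**Step 2**
Reactants: 2 3,5-bis(methoxymethoxy)phenol
Product: 3 [3,5-bis(methoxymethoxy)phenoxy]tri(propan-2-yl)silane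
Conditions: TIPSCl, imidazole, DMF, rt
Reagents that add atoms: chlorotri(propan-2-yl)silane (TIPSCl), CC(C)[Si](Cl)(C(C)C)C(C)C
Why: Standard silylation of the one remaining phenol gives a symmetric arene in which the bulky, non-coordinating silyl ether withstands n-BuLi and leaves the carbon between the two acetal oxygens as the only strongly activated site.

**Step 3**
Reactants: 3 [3,5-bis(methoxymethoxy)phenoxy]tri(propan-2-yl)silane; 4 1-bromo-3-methylbut-2-ene (prenyl bromide)
Product: 6 [3,5-bis(methoxymethoxy)-4-(3-methylbut-2-en-1-yl)phenoxy]tri(propan-2-yl)silane, via aryllithium 5 (not isolated)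
Conditions: n-BuLi, THF, 0 °C; CuI (10 mol%), then 4, −78 °C → rt
Reagents that add atoms: 1-bromo-3-methylbut-2-ene (4), CC(C)=CCBr
Why: Directed ortho-metalation at the carbon flanked by both methoxymethoxy groups (double chelation of lithium) followed by copper-assisted SN2 alkylation of the aryl anion with the allylic bromide should install the prenyl group at one defined position.

**Step 4**
Reactants: 6 [3,5-bis(methoxymethoxy)-4-(3-methylbut-2-en-1-yl)phenoxy]tri(propan-2-yl)silane
Product: 7 3,5-bis(methoxymethoxy)-4-(3-methylbut-2-en-1-yl)phenol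
Conditions: TBAF, THF, 0 °C; aq. NH4Cl
Reagents that add atoms: none
Why: Fluoride-mediated desilylation of the aryl silyl ether frees the phenol needed to direct the formylation, the acetals and the trisubstituted alkene being inert to fluoride.

**Step 5**
Reactants: 7 3,5-bis(methoxymethoxy)-4-(3-methylbut-2-en-1-yl)phenol
Product: 8 6-hydroxy-2,4-bis(methoxymethoxy)-3-(3-methylbut-2-en-1-yl)benzaldehyde
Conditions: MgCl2, Et3N, (CH2O)n, THF, reflux; cold dilute citric acid work-up
Reagents that add atoms: paraformaldehyde (as formaldehyde), C=O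
Why: Magnesium-phenoxide-directed ortho-formylation (Casnati–Skattebøl reaction) delivers formaldehyde only ortho to the free hydroxyl, the two ortho positions are equivalent by symmetry so that one salicylaldehyde should result, and a second formaldehyde acts as the hydride acceptor under basic conditions that the acetals tolerate.

**Step 6**
Reactants: 8 6-hydroxy-2,4-bis(methoxymethoxy)-3-(3-methylbut-2-en-1-yl)benzaldehyde
Product: 9 6-[tert-butyl(dimethyl)silyl]oxy-2,4-bis(methoxymethoxy)-3-(3-methylbut-2-en-1-yl)benzaldehyde
Conditions: TBSCl, imidazole, DMAP (cat.), DMF, rt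
Reagents that add atoms: tert-butyl(chloro)dimethylsilane (TBSCl), CC(C)(C)[Si](C)(C)Cl
Why: Silylation of the chelated phenol removes the acidic proton before the organolithium addition and gives an aryl silyl ether that fluoride can later cleave without touching the three acetals.

**Step 7**
Reactants: 10 1-(4-hydroxyphenyl)ethan-1-one (4-hydroxyacetophenone); 4 1-bromo-3-methylbut-2-ene
Product: 11 1-[4-hydroxy-3-(3-methylbut-2-en-1-yl)phenyl]ethan-1-one
Conditions: KOH (1.1 equiv), H2O, 4, rt; chromatography
Reagents that add atoms: 1-bromo-3-methylbut-2-ene (4), CC(C)=CCBr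
Why: Ortho C-alkylation of the phenoxide in water, where hydrogen bonding to oxygen diverts part of the allylic alkylation to carbon, is the known direct entry to this ketone, with only modest conversion expected and the O-prenyl ether removed by chromatography.

**Step 8**
Reactants: 11 1-[4-hydroxy-3-(3-methylbut-2-en-1-yl)phenyl]ethan-1-one
Product: 12 1-[4-(methoxymethoxy)-3-(3-methylbut-2-en-1-yl)phenyl]ethan-1-one
Conditions: MOMCl, i-Pr2NEt, CH2Cl2, 0 °C → rt
Reagents that add atoms: chloromethyl methyl ether (MOMCl), COCCl
Why: O-alkylation of the phenol with the chloromethyl ether under amine base protects it against the two equivalents of alkyllithium used in step 10.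

**Step 9**
Reactants: 12 1-[4-(methoxymethoxy)-3-(3-methylbut-2-en-1-yl)phenyl]ethan-1-one
Product: 13 (E)-N'-{1-[4-(methoxymethoxy)-3-(3-methylbut-2-en-1-yl)phenyl]ethylidene}-2,4,6-tri(propan-2-yl)benzenesulfonohydrazide
Conditions: 2,4,6-triisopropylbenzenesulfonohydrazide, PPTS (cat.), THF, 4 Å MS, rt
Reagents that add atoms: 2,4,6-tri(propan-2-yl)benzenesulfonohydrazide, NNS(=O)(=O)c1c(C(C)C)cc(C(C)C)cc1C(C)C
Why: Condensation of the methyl ketone with the hindered arenesulfonyl hydrazide gives the E hydrazone needed for a Shapiro reaction, the 2,4,6-triisopropyl groups preventing lithiation of the sulfonyl arene.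

**Step 10**
Reactants: 13 (E)-N'-{1-[4-(methoxymethoxy)-3-(3-methylbut-2-en-1-yl)phenyl]ethylidene}-2,4,6-tri(propan-2-yl)benzenesulfonohydrazide; 9 6-[tert-butyl(dimethyl)silyl]oxy-2,4-bis(methoxymethoxy)-3-(3-methylbut-2-en-1-yl)benzaldehyde
Product: 16 rac-1-{6-[tert-butyl(dimethyl)silyl]oxy-2,4-bis(methoxymethoxy)-3-(3-methylbut-2-en-1-yl)phenyl}-2-[4-(methoxymethoxy)-3-(3-methylbut-2-en-1-yl)phenyl]prop-2-en-1-ol, via hydrazone dianion 14 (not isolated), via vinyllithium 15 (not isolated)
Conditions: n-BuLi (2.05 equiv), THF, −78 °C → 0 °C (N2 evolution); −78 °C, 9; AcOH, −78 °C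
Reagents that add atoms: none
Why: In this Shapiro reaction the dianion loses sulfinate and dinitrogen to give the 1-arylvinyllithium, whose 1,2-addition to the non-enolisable aldehyde forms the C3–C4 bond, the new carbinol centre being racemic and erased in step 11 and the cold acidic quench keeping the silyl group on the phenol oxygen.

**Step 11**
Reactants: 16 rac-1-{6-[tert-butyl(dimethyl)silyl]oxy-2,4-bis(methoxymethoxy)-3-(3-methylbut-2-en-1-yl)phenyl}-2-[4-(methoxymethoxy)-3-(3-methylbut-2-en-1-yl)phenyl]prop-2-en-1-ol
Product: 17 1-{6-[tert-butyl(dimethyl)silyl]oxy-2,4-bis(methoxymethoxy)-3-(3-methylbut-2-en-1-yl)phenyl}-2-[4-(methoxymethoxy)-3-(3-methylbut-2-en-1-yl)phenyl]prop-2-en-1-one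
Conditions: Dess–Martin periodinane, pyridine, CH2Cl2, 0 °C → rt
Reagents that add atoms: none
Why: Dess–Martin oxidation of the doubly activated (benzylic and allylic) secondary alcohol under pyridine buffer should give the cross-conjugated enone without affecting the silyl ether, the acetals or the prenyl alkenes, and it removes the only stereocentre present so far.

**Step 12**
Reactants: 17 1-{6-[tert-butyl(dimethyl)silyl]oxy-2,4-bis(methoxymethoxy)-3-(3-methylbut-2-en-1-yl)phenyl}-2-[4-(methoxymethoxy)-3-(3-methylbut-2-en-1-yl)phenyl]prop-2-en-1-one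
Product: 18 1-[6-hydroxy-2,4-bis(methoxymethoxy)-3-(3-methylbut-2-en-1-yl)phenyl]-2-[4-(methoxymethoxy)-3-(3-methylbut-2-en-1-yl)phenyl]prop-2-en-1-one
Conditions: Et3N·3HF, THF, 0 °C → rt; pH 7 buffer; used at once
Reagents that add atoms: none
Why: Cleavage of the aryl silyl ether with a weakly acidic fluoride source in which no free base is present releases the phenol in its neutral, carbonyl-chelated form and so avoids the phenoxide that would trigger racemic ring closure, the acetals being stable to these conditions.

**Step 13**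
Reactants: 18 1-[6-hydroxy-2,4-bis(methoxymethoxy)-3-(3-methylbut-2-en-1-yl)phenyl]-2-[4-(methoxymethoxy)-3-(3-methylbut-2-en-1-yl)phenyl]prop-2-en-1-one
Product: 20 (3R)-5,7-bis(methoxymethoxy)-3-[4-(methoxymethoxy)-3-(3-methylbut-2-en-1-yl)phenyl]-6-(3-methylbut-2-en-1-yl)-2,3-dihydro-4H-chromen-4-one, via enol 19 (not isolated)
Conditions: quinine- or quinidine-derived 3,5-bis(trifluoromethyl)phenyl squaramide (10 mol%, of the series that gives 3R), toluene (0.02 M), −40 °C; AcOH quench, cold filtration through silica
Reagents that add atoms: none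
Why: Proposed new method: the quinuclidine nitrogen of the catalyst takes up the chelated phenol proton while the squaramide N–H bonds hold the ketone oxygen, the phenoxide adds to the unsubstituted terminal methylene of the 2-aryl enone (oxa-Michael) and the catalyst-bound enol 19 is then protonated at C3 by the quinuclidinium N–H within the ion pair. The closest known reaction types are the amine-mediated closure of alpha-methylene deoxybenzoins to racemic isoflavanones and organocatalytic conjugate addition–enantioselective protonation on alpha-substituted acceptors, whose combination in one intramolecular oxa-Michael event has not been shown on this substrate class. Ring C closes in a 6-endo-trig mode by formation of the O1–C2 bond. The C3 stereocentre is controlled by the catalyst alone, through the face of the planar enol to which the ammonium proton is delivered, and the pseudo-enantiomer of the catalyst is chosen to give 3R. The 6-prenyl rather than 8-prenyl pattern is secured because the only free phenol is the one para to the A-ring prenyl group, the oxygen between the acyl and prenyl carbons being a methoxymethyl ether. Enantioselectivity requires the catalysed path to outrun uncatalysed closure and enolisation of the product, which the internal O–H···O=C hydrogen bond of 18 (it turns the vinyl group away from the phenol oxygen until a base intervenes), the non-polar solvent, the low temperature and the acidic quench are meant to ensure.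

**Step 14**
Reactants: 20 (3R)-5,7-bis(methoxymethoxy)-3-[4-(methoxymethoxy)-3-(3-methylbut-2-en-1-yl)phenyl]-6-(3-methylbut-2-en-1-yl)-2,3-dihydro-4H-chromen-4-one
Product: 21 (3R)-5,7-dihydroxy-3-[4-hydroxy-3-(3-methylbut-2-en-1-yl)phenyl]-6-(3-methylbut-2-en-1-yl)-2,3-dihydro-4H-chromen-4-one
Conditions: methanolic HCl (1.25 M), THF, 0 °C → rt; quench into pH 7 phosphate buffer
Reagents that add atoms: none
Why: Acid-catalysed acetal exchange with methanol removes the three methoxymethyl groups as dimethoxymethane, the peri 5-O-acetal first, and the absence of base together with low temperature and quenching as soon as the last acetal is gone should keep acid-catalysed enolisation at C3 and cyclisation of the prenyl groups onto the new phenols from competing.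

**Compound list**

1 | benzene-1,3,5-triol (phloroglucinol) | Oc1cc(O)cc(O)c1 | starting material
2 | 3,5-bis(methoxymethoxy)phenol | COCOc1cc(O)cc(OCOC)c1 | intermediate
3 | [3,5-bis(methoxymethoxy)phenoxy]tri(propan-2-yl)silane | COCOc1cc(OCOC)cc(O[Si](C(C)C)(C(C)C)C(C)C)c1 | intermediate
4 | 1-bromo-3-methylbut-2-ene (prenyl bromide) | CC(C)=CCBr | starting material
5 | aryllithium: {2,6-bis(methoxymethoxy)-4-[tri(propan-2-yl)silyloxy]phenyl}lithium (not isolated) | [Li]c1c(OCOC)cc(O[Si](C(C)C)(C(C)C)C(C)C)cc1OCOC | intermediate
6 | [3,5-bis(methoxymethoxy)-4-(3-methylbut-2-en-1-yl)phenoxy]tri(propan-2-yl)silane | CC(C)=CCc1c(OCOC)cc(O[Si](C(C)C)(C(C)C)C(C)C)cc1OCOC | intermediate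
7 | 3,5-bis(methoxymethoxy)-4-(3-methylbut-2-en-1-yl)phenol | CC(C)=CCc1c(OCOC)cc(O)cc1OCOC | intermediate
8 | 6-hydroxy-2,4-bis(methoxymethoxy)-3-(3-methylbut-2-en-1-yl)benzaldehyde | O=Cc1c(O)cc(OCOC)c(CC=C(C)C)c1OCOC | intermediate
9 | 6-[tert-butyl(dimethyl)silyl]oxy-2,4-bis(methoxymethoxy)-3-(3-methylbut-2-en-1-yl)benzaldehyde | O=Cc1c(O[Si](C)(C)C(C)(C)C)cc(OCOC)c(CC=C(C)C)c1OCOC | intermediate
10 | 1-(4-hydroxyphenyl)ethan-1-one (4-hydroxyacetophenone) | CC(=O)c1ccc(O)cc1 | starting material
11 | 1-[4-hydroxy-3-(3-methylbut-2-en-1-yl)phenyl]ethan-1-one | CC(=O)c1ccc(O)c(CC=C(C)C)c1 | intermediate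
12 | 1-[4-(methoxymethoxy)-3-(3-methylbut-2-en-1-yl)phenyl]ethan-1-one | CC(=O)c1ccc(OCOC)c(CC=C(C)C)c1 | intermediate
13 | (E)-N'-{1-[4-(methoxymethoxy)-3-(3-methylbut-2-en-1-yl)phenyl]ethylidene}-2,4,6-tri(propan-2-yl)benzenesulfonohydrazide | C/C(=N\NS(=O)(=O)c1c(C(C)C)cc(C(C)C)cc1C(C)C)c1ccc(OCOC)c(CC=C(C)C)c1 | intermediate
14 | hydrazone dianion: N,C-dilithio derivative of 13, lithiated at nitrogen and at the methyl carbon (not isolated) | [Li]C/C(=N\N([Li])S(=O)(=O)c1c(C(C)C)cc(C(C)C)cc1C(C)C)c1ccc(OCOC)c(CC=C(C)C)c1 | intermediate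
15 | vinyllithium: {1-[4-(methoxymethoxy)-3-(3-methylbut-2-en-1-yl)phenyl]ethenyl}lithium (not isolated) | [Li]C(=C)c1ccc(OCOC)c(CC=C(C)C)c1 | intermediate
16 | rac-1-{6-[tert-butyl(dimethyl)silyl]oxy-2,4-bis(methoxymethoxy)-3-(3-methylbut-2-en-1-yl)phenyl}-2-[4-(methoxymethoxy)-3-(3-methylbut-2-en-1-yl)phenyl]prop-2-en-1-ol (racemate) | C=C(c1ccc(OCOC)c(CC=C(C)C)c1)C(O)c1c(O[Si](C)(C)C(C)(C)C)cc(OCOC)c(CC=C(C)C)c1OCOC | intermediate
17 | 1-{6-[tert-butyl(dimethyl)silyl]oxy-2,4-bis(methoxymethoxy)-3-(3-methylbut-2-en-1-yl)phenyl}-2-[4-(methoxymethoxy)-3-(3-methylbut-2-en-1-yl)phenyl]prop-2-en-1-one | C=C(c1ccc(OCOC)c(CC=C(C)C)c1)C(=O)c1c(O[Si](C)(C)C(C)(C)C)cc(OCOC)c(CC=C(C)C)c1OCOC | intermediate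
18 | 1-[6-hydroxy-2,4-bis(methoxymethoxy)-3-(3-methylbut-2-en-1-yl)phenyl]-2-[4-(methoxymethoxy)-3-(3-methylbut-2-en-1-yl)phenyl]prop-2-en-1-one | C=C(c1ccc(OCOC)c(CC=C(C)C)c1)C(=O)c1c(O)cc(OCOC)c(CC=C(C)C)c1OCOC | intermediate
19 | enol: 5,7-bis(methoxymethoxy)-3-[4-(methoxymethoxy)-3-(3-methylbut-2-en-1-yl)phenyl]-6-(3-methylbut-2-en-1-yl)-2H-chromen-4-ol, catalyst-bound (not isolated) | OC1=C(c2ccc(OCOC)c(CC=C(C)C)c2)COc2cc(OCOC)c(CC=C(C)C)c(OCOC)c12 | intermediate
20 | (3R)-5,7-bis(methoxymethoxy)-3-[4-(methoxymethoxy)-3-(3-methylbut-2-en-1-yl)phenyl]-6-(3-methylbut-2-en-1-yl)-2,3-dihydro-4H-chromen-4-one | CC(C)=CCc1cc([C@@H]2COc3cc(OCOC)c(CC=C(C)C)c(OCOC)c3C2=O)ccc1OCOC | intermediate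
21 | (3R)-5,7-dihydroxy-3-[4-hydroxy-3-(3-methylbut-2-en-1-yl)phenyl]-6-(3-methylbut-2-en-1-yl)-2,3-dihydro-4H-chromen-4-one | CC(C)=CCc1cc([C@@H]2COc3cc(O)c(CC=C(C)C)c(O)c3C2=O)ccc1O | target

**Step count and risks**

Total: 14 steps. Longest linear sequence: 11 steps (steps 1–6, then 10–14); the B-ring branch is steps 7–9.

Steps most likely to fail:

1. Step 13. The protonation at C3 may show poor facial selectivity, or racemic background closure and amine-mediated enolisation of the product may erode the enantiomeric purity. The stereocentre would then be set by known chemistry after a deliberately racemic closure. The fallback sets out from 18: catalytic Et3N in CH2Cl2 at rt should close it to the racemic tri-MOM isoflavanone F1. Asymmetric transfer hydrogenation under dynamic kinetic resolution [RuCl(p-cymene)((R,R)-TsDPEN), HCO2H/Et3N, EtOAc, rt] follows; the amine keeps C3 epimerising while hydride is delivered to one enantiomer of the ketone. This should give the cis-(3R,4R)-isoflavan-4-ol F2 (the (S,S) catalyst is taken if the sense proves opposite). Dess–Martin oxidation with pyridine buffer then restores the ketone without touching C3, and the route is rejoined at 20.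

2. Step 14. Configuration at C3 may be lost through acid-catalysed enolisation while the two non-chelated acetals are slowly cleaved, or a prenyl group may cyclise onto its neighbouring phenol under acid. The acetals would then be exchanged for silyl ethers under buffered aprotic conditions, and the silyl ethers removed with the fluoride source already used in step 12. The fallback sets out from 20: TESOTf and 2,2'-bipyridyl in CH2Cl2 at 0 °C should convert the three aryl methoxymethyl ethers into the (3R)-tris(triethylsilyl) ether F3. Et3N·3HF in THF at 0 °C → rt then frees the phenols, and the route is rejoined at 21.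

3. Step 7. Alkylation may occur at oxygen instead of carbon, together with double alkylation, leaving little C-prenyl ketone. The prenyl group would then be introduced by cross-coupling. The fallback sets out from 10: ortho-bromination (NBS, MeCN, rt) should give 1-(3-bromo-4-hydroxyphenyl)ethan-1-one F4. MOMCl/i-Pr2NEt should give 1-[3-bromo-4-(methoxymethoxy)phenyl]ethan-1-one F5. Suzuki–Miyaura coupling with 4,4,5,5-tetramethyl-2-(3-methylbut-2-en-1-yl)-1,3,2-dioxaborolane [Pd(dppf)Cl2, K3PO4, THF–H2O, 70 °C] should then give the linear prenyl arene, and the route is rejoined at 12.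

**Further compounds**

F1 | step 13 | racemic 5,7-bis(methoxymethoxy)-3-[4-(methoxymethoxy)-3-(3-methylbut-2-en-1-yl)phenyl]-6-(3-methylbut-2-en-1-yl)-2,3-dihydro-4H-chromen-4-one | CC(C)=CCc1cc(C2COc3cc(OCOC)c(CC=C(C)C)c(OCOC)c3C2=O)ccc1OCOC
F2 | step 13 | (3R,4R)-5,7-bis(methoxymethoxy)-3-[4-(methoxymethoxy)-3-(3-methylbut-2-en-1-yl)phenyl]-6-(3-methylbut-2-en-1-yl)-3,4-dihydro-2H-chromen-4-ol (cis) | CC(C)=CCc1cc([C@@H]2COc3cc(OCOC)c(CC=C(C)C)c(OCOC)c3[C@@H]2O)ccc1OCOC
F3 | step 14 | (3R)-5,7-bis(triethylsilyloxy)-3-[4-(triethylsilyloxy)-3-(3-methylbut-2-en-1-yl)phenyl]-6-(3-methylbut-2-en-1-yl)-2,3-dihydro-4H-chromen-4-one | CC(C)=CCc1cc([C@@H]2COc3cc(O[Si](CC)(CC)CC)c(CC=C(C)C)c(O[Si](CC)(CC)CC)c3C2=O)ccc1O[Si](CC)(CC)CC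
F4 | step 7 | 1-(3-bromo-4-hydroxyphenyl)ethan-1-one | CC(=O)c1ccc(O)c(Br)c1
F5 | step 7 | 1-[3-bromo-4-(methoxymethoxy)phenyl]ethan-1-one | CC(=O)c1ccc(OCOC)c(Br)c1
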